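**Plan**

- Retrosynthesis: the three benzyl groups are put back, then ring B (benzoic acid ring: C1 carboxyl, C2 hydroxyl, C3 chlorine, C4 methyl, C5 hydrogen, C6 aryloxy) is cut at C1–C6 and C4–C5. Its contiguous carbons C1–C4 map onto C3–C6 of a 2-pyranone, and C5–C6 onto an aryl ethynyl ether whose oxygen already sits on ring A.
- Ring A arm: 3-methoxysalicylic acid is para-hydroxylated, esterified and 5-O-benzylated. The phenol is then vinylated, brominated and dehydrobrominated twice to the ethynyl ether, so no alkyllithium ever meets the methyl ester.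
- Ring B arm: dibenzyl malonate and the acetylketene precursor give the 3-benzyloxycarbonyl-4-hydroxypyranone, which is chlorinated at C5 and O-benzylated.
- Union: cycloaddition of the two arms with loss of CO2 forms ring B in one operation; BCl3 with a cation scavenger then removes the benzyl ester and both benzyl ethers.
- Stereochemistry: the target has no stereocentre. The only stereo-elements on the way (Z-bromovinyl ether, racemic dibromide, racemic bridged lactone) are erased.

Key step: step 10

Remark: compound 8 is written as the Z isomer expected from amine-induced elimination; any E isomer should converge on the same alkyne in step 6, and intermediates 7 and 19 are racemic.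

**Route**

Step 1
Reactants: 1 2-hydroxy-3-methoxybenzoic acid
Product: 3 2,5-dihydroxy-3-methoxybenzoic acid, via aryl sulfate 2 (not isolated)
Conditions: K2S2O8, aq NaOH, 0 °C to rt; then aq HCl, 90 °C
Reagents that add atoms: potassium peroxodisulfate, [K+].[K+].[O-]S(=O)(=O)OOS(=O)(=O)[O-]
Why: Elbs persulfate oxidation, in which the phenolate should be attacked by peroxodisulfate at the only free ortho/para carbon (C5) and the aryl sulfate hydrolysed by acid; the free acid is used because the alkaline medium would saponify an ester.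

Step 2
Reactants: 3 2,5-dihydroxy-3-methoxybenzoic acid
Product: 4 methyl 2,5-dihydroxy-3-methoxybenzoate
Conditions: MeOH, H2SO4 (cat.), reflux, N2
Reagents that add atoms: methanol, CO
Why: Fischer esterification, routine for salicylic acids and run under nitrogen to protect the hydroquinone from air.

Step 3
Reactants: 4 methyl 2,5-dihydroxy-3-methoxybenzoate
Product: 5 methyl 5-(benzyloxy)-2-hydroxy-3-methoxybenzoate
Conditions: BnBr (1.05 equiv), K2CO3, acetone, reflux
Reagents that add atoms: benzyl bromide, BrCc1ccccc1
Why: Williamson etherification that should occur only at the 5-hydroxyl, since the 2-hydroxyl is hydrogen-bonded to the ester and flanked by two ortho substituents (as in mono-benzylation of gentisate esters).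

Step 4
Reactants: 5 methyl 5-(benzyloxy)-2-hydroxy-3-methoxybenzoate
Product: 6 methyl 5-(benzyloxy)-2-(ethenyloxy)-3-methoxybenzoate
Conditions: Cu(OAc)2, 2,4,6-trivinylcyclotriboroxane–pyridine complex, pyridine, CH2Cl2, air, rt
Reagents that add atoms: 2,4,6-trivinylcyclotriboroxane–pyridine complex, C=CB1OB(C=C)OB(C=C)O1.c1ccncc1
Why: Chan–Lam O-vinylation, in which the vinyl group is passed from boron to divalent copper and coupled with the aryloxide while air turns the copper over; the neutral conditions spare ester and benzyl ether.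

Step 5
Reactants: 6 methyl 5-(benzyloxy)-2-(ethenyloxy)-3-methoxybenzoate
Product: 8 methyl 5-(benzyloxy)-2-{[(Z)-2-bromoethenyl]oxy}-3-methoxybenzoate, via dibromoethyl ether 7 (not isolated)
Conditions: Br2 (1.0 equiv), CH2Cl2, −78 °C; then DBU, −78 °C to rt
Reagents that add atoms: bromine, BrBr
Why: bromine should add to the enol ether double bond far faster than it substitutes the arene at −78 °C, and the α-bromo ether then loses HBr to the amidine base (classical route to β-bromovinyl ethers, mainly Z).

Step 6
Reactants: 8 methyl 5-(benzyloxy)-2-{[(Z)-2-bromoethenyl]oxy}-3-methoxybenzoate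
Product: 10 methyl 5-(benzyloxy)-2-(ethynyloxy)-3-methoxybenzoate, via lithium acetylide 9 (not isolated)
Conditions: LiN(i-Pr)2 (2.2 equiv, commercial solution), THF, −78 °C; then aq NH4Cl, −78 °C
Reagents that add atoms: none
Why: anti-periplanar E2 dehydrobromination of the Z-bromovinyl ether by the lithium amide (the classical alkynyl ether synthesis), with the second equivalent held as the acetylide until the cold quench; the non-enolisable methyl benzoate should be spared at −78 °C.

Step 7
Reactants: 11 dibenzyl malonate; 12 2,2,6-trimethyl-4H-1,3-dioxin-4-one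
Product: 16 benzyl 4-hydroxy-6-methyl-2-oxo-2H-pyran-3-carboxylate, via sodium malonate enolate 13 (not isolated), via acetylketene 14 (not isolated), via acylmalonate enolate 15 (not isolated)
Conditions: NaH, THF, 0 °C; then 12, PhMe, 110 °C (THF and acetone distilled off); then aq HCl
Reagents that add atoms: none
Why: thermal retro-[4+2] of the dioxinone releases acetylketene, which should C-acylate the malonate enolate; the enol oxygen of the acetoacetyl unit then lactonises onto one benzyl ester with loss of benzyl alcohol, as in the known diketene–malonate synthesis of 3-alkoxycarbonyl-4-hydroxy-6-methyl-2-pyranones.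

Step 8
Reactants: 16 benzyl 4-hydroxy-6-methyl-2-oxo-2H-pyran-3-carboxylate
Product: 17 benzyl 5-chloro-4-hydroxy-6-methyl-2-oxo-2H-pyran-3-carboxylate
Conditions: SO2Cl2 (1.05 equiv), CH2Cl2, 0 °C to rt, dark
Reagents that add atoms: sulfuryl chloride, O=S(=O)(Cl)Cl
Why: electrophilic chlorination with C3 blocked by the ester, so substitution should occur at C5, the only ring CH and the vinylogous enol position of the pyranone tautomer (as in C5 halogenation of 3-acyl-4-hydroxy-6-methylpyranones).

Step 9
Reactants: 17 benzyl 5-chloro-4-hydroxy-6-methyl-2-oxo-2H-pyran-3-carboxylate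
Product: 18 benzyl 4-(benzyloxy)-5-chloro-6-methyl-2-oxo-2H-pyran-3-carboxylate
Conditions: BnOH, PPh3, DIAD, THF, 0 °C to rt
Reagents that add atoms: benzyl alcohol, OCc1ccccc1
Why: Mitsunobu etherification, the standard way to alkylate acidic 4-hydroxy-2-pyranones on the 4-oxygen without C-alkylation.

Step 10
Reactants: 10 methyl 5-(benzyloxy)-2-(ethynyloxy)-3-methoxybenzoate (1.5 equiv); 18 benzyl 4-(benzyloxy)-5-chloro-6-methyl-2-oxo-2H-pyran-3-carboxylate
Product: 20 benzyl 2-(benzyloxy)-3-chloro-6-[4-(benzyloxy)-2-methoxy-6-(methoxycarbonyl)phenoxy]-4-methylbenzoate, via bridged lactone 19 (not isolated)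
Conditions: PhMe, 110 °C, sealed tube
Reagents that add atoms: none
Why: The 2-pyranone, electron-poor through its lactone carbonyl and C3 ester (the C5 chlorine offsetting part of the donation from the C4 benzyloxy group), serves as diene and the electron-rich ynol ether as dienophile in an inverse-electron-demand Diels–Alder reaction; the closest known type is the cycloaddition of 3-alkoxycarbonyl-2-pyranones with alkynyl ethers, ynamines and ketene acetals to give benzoates. Ring B closes by an intermolecular [4+2] cycloaddition that forms its C1–C6 bond (pyranone C3 to the oxygen-bearing alkyne carbon) and its C4–C5 bond (pyranone C6 to the terminal alkyne carbon), and the bridged lactone 19 then expels CO2 by retro-[4+2], so the arene appears without an oxidation step. No stereocentre is created in the product, and the two bridgehead centres of racemic 19 vanish on aromatisation. Only one regiochemistry is needed and matched polarisation should secure it: the terminal carbon is the nucleophilic end of the ynol ether, and pyranone C6, the vinylogous acceptor position of the C2 carbonyl and C3 ester, is the electrophilic end of the diene. An aryl ynol ether has no β-hydrogen for the retro-ene loss of ketene that limits alkyl ynol ethers, so it should tolerate the temperature.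

Step 11
Reactants: 20 benzyl 2-(benzyloxy)-3-chloro-6-[4-(benzyloxy)-2-methoxy-6-(methoxycarbonyl)phenoxy]-4-methylbenzoate
Product: 21 isodihydromaldoxin, 3-chloro-2-hydroxy-6-[4-hydroxy-2-methoxy-6-(methoxycarbonyl)phenoxy]-4-methylbenzoic acid
Conditions: BCl3, pentamethylbenzene, CH2Cl2, −78 to 0 °C; then H2O
Reagents that add atoms: none
Why: Lewis-acid debenzylation in which BCl3 ionises the two aryl benzyl ethers and the chelation-activated benzyl ester while pentamethylbenzene traps the benzyl cations; aryl chloride, methyl ester and the methyl ether (meta to its ester, so not chelation-activated) should survive.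

**Compound list**

1 | 2-hydroxy-3-methoxybenzoic acid | COc1cccc(C(=O)O)c1O | starting material
2 | potassium 3-carboxy-4-hydroxy-5-methoxyphenyl sulfate | COc1cc(OS(=O)(=O)[O-])cc(C(=O)O)c1O.[K+] | intermediate (not isolated)
3 | 2,5-dihydroxy-3-methoxybenzoic acid | COc1cc(O)cc(C(=O)O)c1O | intermediate
4 | methyl 2,5-dihydroxy-3-methoxybenzoate | COC(=O)c1cc(O)cc(OC)c1O | intermediate
5 | methyl 5-(benzyloxy)-2-hydroxy-3-methoxybenzoate | COC(=O)c1cc(OCc2ccccc2)cc(OC)c1O | intermediate
6 | methyl 5-(benzyloxy)-2-(ethenyloxy)-3-methoxybenzoate | COC(=O)c1cc(OCc2ccccc2)cc(OC)c1OC=C | intermediate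
7 | methyl 5-(benzyloxy)-2-(1,2-dibromoethoxy)-3-methoxybenzoate (racemic) | COC(=O)c1cc(OCc2ccccc2)cc(OC)c1OC(Br)CBr | intermediate (not isolated)
8 | methyl 5-(benzyloxy)-2-{[(Z)-2-bromoethenyl]oxy}-3-methoxybenzoate | COC(=O)c1cc(OCc2ccccc2)cc(OC)c1O/C=C\Br | intermediate
9 | lithium [4-(benzyloxy)-2-methoxy-6-(methoxycarbonyl)phenoxy]ethynide | COC(=O)c1cc(OCc2ccccc2)cc(OC)c1OC#[C-].[Li+] | intermediate (not isolated)
10 | methyl 5-(benzyloxy)-2-(ethynyloxy)-3-methoxybenzoate | COC(=O)c1cc(OCc2ccccc2)cc(OC)c1OC#C | intermediate
11 | dibenzyl malonate | O=C(CC(=O)OCc1ccccc1)OCc1ccccc1 | starting material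
12 | 2,2,6-trimethyl-4H-1,3-dioxin-4-one | CC1=CC(=O)OC(C)(C)O1 | starting material
13 | sodium enolate of dibenzyl malonate | [Na+].O=C([CH-]C(=O)OCc1ccccc1)OCc1ccccc1 | intermediate (not isolated)
14 | acetylketene (but-1-ene-1,3-dione) | CC(=O)C=C=O | intermediate (not isolated)
15 | sodium enolate of dibenzyl 2-(3-oxobutanoyl)propanedioate | CC(=O)CC(=O)[C-](C(=O)OCc1ccccc1)C(=O)OCc1ccccc1.[Na+] | intermediate (not isolated)
16 | benzyl 4-hydroxy-6-methyl-2-oxo-2H-pyran-3-carboxylate | CC1=CC(O)=C(C(=O)OCc2ccccc2)C(=O)O1 | intermediate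
17 | benzyl 5-chloro-4-hydroxy-6-methyl-2-oxo-2H-pyran-3-carboxylate | CC1=C(Cl)C(O)=C(C(=O)OCc2ccccc2)C(=O)O1 | intermediate
18 | benzyl 4-(benzyloxy)-5-chloro-6-methyl-2-oxo-2H-pyran-3-carboxylate | CC1=C(Cl)C(OCc2ccccc2)=C(C(=O)OCc2ccccc2)C(=O)O1 | intermediate
19 | benzyl 5-(benzyloxy)-6-chloro-8-[4-(benzyloxy)-2-methoxy-6-(methoxycarbonyl)phenoxy]-1-methyl-3-oxo-2-oxabicyclo[2.2.2]octa-5,7-diene-4-carboxylate (racemic; the bicycle allows one relative configuration only) | O=C1OC2(C)C=C(Oc3c(OC)cc(OCc4ccccc4)cc3C(=O)OC)C1(C(=O)OCc1ccccc1)C(OCc1ccccc1)=C2Cl | intermediate (not isolated)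
20 | benzyl 2-(benzyloxy)-3-chloro-6-[4-(benzyloxy)-2-methoxy-6-(methoxycarbonyl)phenoxy]-4-methylbenzoate | COC(=O)c1cc(OCc2ccccc2)cc(OC)c1Oc1cc(C)c(Cl)c(OCc2ccccc2)c1C(=O)OCc1ccccc1 | intermediate
21 | isodihydromaldoxin, 3-chloro-2-hydroxy-6-[4-hydroxy-2-methoxy-6-(methoxycarbonyl)phenoxy]-4-methylbenzoic acid | COC(=O)c1cc(O)cc(OC)c1Oc1cc(C)c(Cl)c(O)c1C(=O)O | target

**Summary**

Total step count: 11. Longest linear sequence: 8 steps (steps 1–6, 10, 11); the pyranone arm is 3 steps (7–9).

**Steps most likely to fail**

1. Step 10. The cycloaddition may be too slow, because the 4-benzyloxy group feeds electron density into the diene, while the ynol ether is consumed by thermal oligomerisation. The fallback redesigns the diene with an acyl group on the 4-oxygen. Setting out from 17, acetylation (Ac2O, pyridine, CH2Cl2, 0 °C) should give benzyl 4-(acetyloxy)-5-chloro-6-methyl-2-oxo-2H-pyran-3-carboxylate F1, a markedly more electron-poor diene. Heating F1 with 10 in toluene would pass through the bridged lactone benzyl 5-(acetyloxy)-6-chloro-8-[4-(benzyloxy)-2-methoxy-6-(methoxycarbonyl)phenoxy]-1-methyl-3-oxo-2-oxabicyclo[2.2.2]octa-5,7-diene-4-carboxylate F2 (not isolated) and, after loss of CO2, give benzyl 2-(acetyloxy)-3-chloro-6-[4-(benzyloxy)-2-methoxy-6-(methoxycarbonyl)phenoxy]-4-methylbenzoate F3. Methanolysis of the aryl acetate (K2CO3 cat., MeOH, 0 °C; the doubly ortho-substituted benzyl ester should not exchange) would give benzyl 3-chloro-2-hydroxy-6-[4-(benzyloxy)-2-methoxy-6-(methoxycarbonyl)phenoxy]-4-methylbenzoate F4. F4 would be debenzylated under the conditions of step 11, so the route is rejoined at 21.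

2. Step 6. The terminal aryl ynol ether may be lost by hydration to the aryl acetate or by oligomerisation during aqueous work-up, chromatography and concentration; attack of amide or acetylide on the methyl ester is the lesser concern at −78 °C. The fallback carries the alkyne as a storable C-silyl derivative. Setting out from 8, the acetylide 9 is formed as in step 6 but quenched with Me3SiCl, giving methyl 5-(benzyloxy)-3-methoxy-2-{[2-(trimethylsilyl)ethynyl]oxy}benzoate F5, which can be purified and kept. Immediately before the cycloaddition, Bu4NF (THF, −78 °C) would release 10, which after a cold aqueous wash and solvent exchange is taken straight into step 10, so the route is rejoined at 10.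

3. Step 8. Chlorination may stray, by ipso attack at the ester-bearing C3 or by over-chlorination, instead of clean substitution at C5. The fallback installs the chlorine before the ring exists. Setting out from 12, N-chlorosuccinimide in AcOH should give 5-chloro-2,2,6-trimethyl-4H-1,3-dioxin-4-one F6. Heated in toluene with the enolate 13 (made from 11 as in step 7), F6 should release 2-chloro-3-oxobut-1-en-1-one F7 (not isolated). F7 would C-acylate 13 to the sodium enolate of dibenzyl 2-(2-chloro-3-oxobutanoyl)propanedioate F8 (not isolated), which lactonises with loss of benzyl alcohol to 17 after acidification, so the route is rejoined at 17 with the chlorine position fixed by construction.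

**Further compounds**

F1 | step 10 | benzyl 4-(acetyloxy)-5-chloro-6-methyl-2-oxo-2H-pyran-3-carboxylate | CC1=C(Cl)C(OC(C)=O)=C(C(=O)OCc2ccccc2)C(=O)O1
F2 | step 10 | benzyl 5-(acetyloxy)-6-chloro-8-[4-(benzyloxy)-2-methoxy-6-(methoxycarbonyl)phenoxy]-1-methyl-3-oxo-2-oxabicyclo[2.2.2]octa-5,7-diene-4-carboxylate (racemic, not isolated) | O=C1OC2(C)C=C(Oc3c(OC)cc(OCc4ccccc4)cc3C(=O)OC)C1(C(=O)OCc1ccccc1)C(OC(C)=O)=C2Cl
F3 | step 10 | benzyl 2-(acetyloxy)-3-chloro-6-[4-(benzyloxy)-2-methoxy-6-(methoxycarbonyl)phenoxy]-4-methylbenzoate | COC(=O)c1cc(OCc2ccccc2)cc(OC)c1Oc1cc(C)c(Cl)c(OC(C)=O)c1C(=O)OCc1ccccc1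
F4 | step 10 | benzyl 3-chloro-2-hydroxy-6-[4-(benzyloxy)-2-methoxy-6-(methoxycarbonyl)phenoxy]-4-methylbenzoate | COC(=O)c1cc(OCc2ccccc2)cc(OC)c1Oc1cc(C)c(Cl)c(O)c1C(=O)OCc1ccccc1
F5 | step 6 | methyl 5-(benzyloxy)-3-methoxy-2-{[2-(trimethylsilyl)ethynyl]oxy}benzoate | COC(=O)c1cc(OCc2ccccc2)cc(OC)c1OC#C[Si](C)(C)C
F6 | step 8 | 5-chloro-2,2,6-trimethyl-4H-1,3-dioxin-4-one | CC1=C(Cl)C(=O)OC(C)(C)O1
F7 | step 8 | 2-chloro-3-oxobut-1-en-1-one (not isolated) | CC(=O)C(Cl)=C=O
F8 | step 8 | sodium enolate of dibenzyl 2-(2-chloro-3-oxobutanoyl)propanedioate (racemic, not isolated) | CC(=O)C(Cl)C(=O)[C-](C(=O)OCc1ccccc1)C(=O)OCc1ccccc1.[Na+]
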